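## Analysis of the target

Pterocarpan numbering is used throughout: ring A is C1–C4, C4a, C11b; ring B holds O5, C6, C6a, C11a; ring C holds O11; ring D is C6b–C10a; ring E is the dimethylpyran on C1 (oxygen) and C2 (carbon). The target is a cis-pterocarpan in which chroman ring B and dihydrobenzofuran ring C share the C6a–C11a bond, between the phloroglucinol-type ring A and the methoxybenzene ring D. The only stereocentres are C6a and C11a, both S. A 6/5 B/C fusion can only be cis, so one centre dictates the other, and the real problem is the absolute configuration at C6a, a tertiary carbon with no heteroatom. Ring A carries three oxygens in three roles (ring E ether on C1, free phenol on C3, ring B ether on C4a) that have to be told apart. The C11a–O11 bond is a benzylic aryl ether with two ortho oxygens and one para oxygen, so it ionises in acid and can be hydrogenolysed; the free phenol and ring A are easily oxidised. A hidden difficulty is that in a 2'-hydroxyisoflavan precursor the two benzylic methylenes on ring A, C11a and the CH2 of ring E, are almost equally activated towards hydride abstraction. The strategy reads ring B as a [4+2] adduct: O5, C4a, C11b and C11a are an ortho-quinone methide of ring A, and C6–C6a is an enol ether carrying ring D on C6a.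

## Retrosynthetic reasoning

**Target 21 from 20.** The last operation only adjusts spectator groups: in 20 ring E is still a 2H-chromene and O3 is a benzyl ether, and one catalytic hydrogenation saturates the one and cleaves the other. Ring E is carried unsaturated on purpose. A chromene has no sp3 benzylic hydrogen, so the oxidation that closes ring C cannot attack ring E.

**20 from 18.** The C11a–O11 bond is cut. C11a can be oxidised late because its cation is stabilised by the ortho oxygens O1 and O5 and the para oxygen O3, and the 2'-hydroxyl of ring D sits ready to capture it. Since only the cis fusion can form, C11a takes its configuration from C6a, and the stereochemical problem shrinks to one centre in an isoflavan. O3 is an alkyl (benzyl) ether in 18, which makes it a strong para donor for exactly this hydride abstraction.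

**18 from 17 from 16.** The 2'-silyl ether is removed with fluoride. Before that, the C6 methylene is traced back to an acetal carbon bearing the auxiliary alkoxy group in 16. This reduction is placed before ring C exists, because conditions that ionise an acetal would ionise the C11a–O11 bond even more easily.

**16 from 5 and 12 (key disconnection).** C11a–C6a and O5–C6 are cut together. This is the one place where ring B falls apart into two polarity-matched halves, an electron-poor quinone methide released from 5 and the electron-rich enol ether 12, and both halves come from simple aldehydes. The cut also puts the controlling element, the chiral alkoxy group on C6, directly on the reacting alkene and lets it leave later at no extra cost. The forward reaction must release the quinone methide cold, in the presence of 12, and add it to one face of a geometrically pure E alkene.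

**5 from 4, 4 from 2 and 3, 2 from 1.** The carbonate is removed, then ring E is opened to the enal 3 and the symmetric dihydroxyaldehyde 2. With O3 benzylated first, only the hydroxyls ortho to the formyl group can close the pyran, so one chromene regioisomer is possible and the remaining hydroxyl is the one that becomes O5.

**12 from 10 and 11, 10 from 8, 8 from 7, 7 from 6.** The enol ether is cut at its vinylic C–O bond, not at the C=C bond. An olefination would give both alkene geometries, and these lead to opposite configurations at C6a. A vinylic C–O coupling keeps the geometry of iodide 10, and 10 is made geometrically pure by syn hydrometalation and iodination of alkyne 8, obtained by one-carbon homologation of the silylated aldehyde 7.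

## Alternatives that were turned down

**Alternative 1:** Ring C is disconnected at C6a–C11a, and ring B is closed afterwards from an ester at C6. In the forward step the diazoester A1, with the ring A benzyl group on the ring D phenol oxygen, is decomposed by Rh2(PTTL)4 (the enantiomer that delivers the drawn configuration) and the carbene inserts into the benzylic C–H bond to give the cis dihydrobenzofuran A2. Ester reduction, desilylation and a Mitsunobu closure of O5–C6 would follow.
- For: both stereocentres are set in one catalytic step without a stoichiometric auxiliary, and C11a–O11 is made as an ordinary ether, so no benzylic oxidation is needed. On both points it is stronger than the chosen route.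
- Against: A1 needs the ring A benzylic alcohol or halide as an alkylating agent, and with two ortho and one para oxygen that electrophile ionises and oligomerises readily. The insertion site is flanked by two ortho substituents. In A2, C6a is alpha to an ester and cis to a bulky aryl group, so it can epimerise to trans, after which ring B cannot close. Ring B still costs three steps.
- Comparison: the chosen route uses an auxiliary (recovered in step 9) instead of a catalyst, but it forms ring B in the stereodefining step, never handles an ionisable ring A benzylic electrophile, and keeps C6a non-enolisable.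

**Alternative 2:** Ring D itself is disconnected (C10a–C6b and C8–C7). The pyrone A3, a cis 3-ethynylchroman-4-yl ether of a bromopyrone, is heated; intramolecular Diels–Alder addition to the alkyne and decarboxylative cycloreversion give the bromopterocarpan A4 with rings C and D closed together. Bromide must then be exchanged for methoxide and the silyl ether removed.
- For: ring C closes with no oxidation at C11a, which is stronger than the chosen route on that point, and the halogen position is fixed by the pyrone.
- Against: ring D is a plain methoxybenzene that can be bought as an aldehyde, so building it earns nothing. The cis C6a/C11a pair must already be present in A3, so the stereochemical problem is only moved to a cis 3-ethynylchroman-4-ol. A3 holds a doubly ortho-oxygenated benzylic ether that has to survive prolonged heating. A late methoxylation on an acid-labile pterocarpan is added.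
- Comparison: the chosen route is shorter, takes ring D as purchased and sets C6a in the ring-forming step; it pays with one benzylic oxidation.

**Alternative 3:** Ring B is disconnected at C11a–C11b and O5–C6 between the ring A/E phenol A5 and the benzofuran aldehyde A6, which already holds rings C and D. A diarylprolinol silyl ether turns A6 into its iminium ion; the carbon of A5 ortho to the free phenol attacks C11a, dearomatising the furan, and the phenol closes on C6 to give the cis lactol A7. Reduction of the lactol carbon and desilylation would finish.
- For: it is the most convergent and shortest plan, a catalytic asymmetric step making ring B and both stereocentres at once. In step economy it is clearly better than the chosen route.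
- Against: the addition must break the aromaticity of a benzofuran whose iminium ion is a weak acceptor, and the adduct can fall apart again by beta-elimination of the ring D phenoxide. A5 has two nucleophilic carbons ortho to its free phenol (the future C11b and C4), so a linear regioisomer should compete. Removing the lactol oxygen of A7 needs ionising conditions at C6 in a molecule whose C11a–O11 bond ionises more easily.
- Comparison: the chosen route is longer, but the methide carbon is already attached to C11b (no regiochemical question), no arene is dearomatised, and the C6 oxygen is removed before the C11a–O11 bond exists.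

Key step: step 8

Assumption: the enol ether is taken to react in its s-trans conformation on the face not covered by the phenyl group of the auxiliary; on this model the (1S,2R)-alcohol 11 leads to (S)-C6a, and if the sense of induction were found reversed, the equally available enantiomer would be used in the same steps.

## Route

Step 1
Reactants: 1 2,4,6-trihydroxybenzaldehyde
Product: 2 4-(benzyloxy)-2,6-dihydroxybenzaldehyde
Conditions: BnBr (1.0 equiv), KHCO3, DMF, rt
Reagents that add atoms: benzyl bromide, BrCc1ccccc1
Why: Williamson etherification under weak base; the 4-hydroxyl, para to the formyl group, is the most acidic and the only one not held in a hydrogen bond to the carbonyl, so one equivalent of halide should alkylate it selectively, and the benzyl group masks O3 until the last step.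

Step 2
Reactants: 2 4-(benzyloxy)-2,6-dihydroxybenzaldehyde; 3 3-methylbut-2-enal
Product: 4 5-(benzyloxy)-7-hydroxy-2,2-dimethyl-2H-chromene-8-carbaldehyde
Conditions: Ca(OH)2, MeOH, rt
Reagents that add atoms: none
Why: Known base-mediated chromene annulation of phenols with enals (aldol-type C-alkylation ortho to the phenoxide, dehydration, oxa-6π electrocyclisation); 2 is symmetric and only its free ortho hydroxyls can close the pyran, so a single regioisomer is possible, and one equivalent of 3 limits a second annulation.

Step 3
Reactants: 4 5-(benzyloxy)-7-hydroxy-2,2-dimethyl-2H-chromene-8-carbaldehyde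
Product: 5 tert-butyl [5-(benzyloxy)-8-formyl-2,2-dimethyl-2H-chromen-7-yl] carbonate
Conditions: Boc2O, i-Pr2NEt, DMAP (cat.), THF, 0 °C → rt
Reagents that add atoms: di-tert-butyl dicarbonate, CC(C)(C)OC(=O)OC(=O)OC(C)(C)C
Why: DMAP-catalysed carbonate formation on the only free phenol gives the O-Boc salicylaldehyde from which the ortho-quinone methide is released in step 8.

Step 4
Reactants: 6 2-hydroxy-4-methoxybenzaldehyde
Product: 7 4-methoxy-2-(triisopropylsilyloxy)benzaldehyde
Conditions: TIPSCl, imidazole, DMF, rt
Reagents that add atoms: chlorotriisopropylsilane, CC(C)[Si](Cl)(C(C)C)C(C)C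
Why: Standard phenol silylation; the bulky silyl ether should survive the organolithium, zirconium, copper and Lewis acid steps and is later removed by fluoride without touching the benzyl ether or the chromene.

Step 5
Reactants: 7 4-methoxy-2-(triisopropylsilyloxy)benzaldehyde
Product: 8 1-ethynyl-4-methoxy-2-(triisopropylsilyloxy)benzene
Conditions: TMSCHN2, LDA, THF, −78 °C → rt
Reagents that add atoms: (trimethylsilyl)diazomethane, C[Si](C)(C)C=[N+]=[N-]
Why: Colvin rearrangement (addition of lithiated trimethylsilyldiazomethane to the aldehyde, Peterson-type elimination, loss of N2 and 1,2-hydride shift) gives the terminal alkyne under non-protic conditions that spare the aryl silyl ether.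

Step 6
Reactants: 8 1-ethynyl-4-methoxy-2-(triisopropylsilyloxy)benzene
Product: 10 (E)-1-(2-iodoethenyl)-4-methoxy-2-(triisopropylsilyloxy)benzene, via Cp2Zr(Cl)-alkenyl intermediate 9 (not isolated)
Conditions: Cp2Zr(H)Cl, THF, rt; then I2, 0 °C
Reagents that add atoms: iodine, II
Why: Hydrozirconation is a syn addition that puts zirconium on the terminal carbon, and iodinolysis of the C–Zr bond goes with retention, so the E iodide should form free of its Z isomer.

Step 7
Reactants: 10 (E)-1-(2-iodoethenyl)-4-methoxy-2-(triisopropylsilyloxy)benzene; 11 (1S,2R)-trans-2-phenylcyclohexanol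
Product: 12 (E)-2-[4-methoxy-2-(triisopropylsilyloxy)phenyl]ethenyl (1S,2R)-2-phenylcyclohexyl ether
Conditions: CuI (10 mol %), 3,4,7,8-tetramethyl-1,10-phenanthroline (20 mol %), Cs2CO3, toluene, 80 °C
Reagents that add atoms: none
Why: Ullmann-type copper-catalysed C–O coupling of a vinyl iodide with an alcohol, a reaction known to keep the alkene geometry; 11 is used in excess and recovered, and the E iodide has no hydrogen anti to iodine for elimination.

Step 8
Reactants: 5 tert-butyl [5-(benzyloxy)-8-formyl-2,2-dimethyl-2H-chromen-7-yl] carbonate; 12 (E)-2-[4-methoxy-2-(triisopropylsilyloxy)phenyl]ethenyl (1S,2R)-2-phenylcyclohexyl ether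
Product: 16 (8R,9S)-5-(benzyloxy)-9-[4-methoxy-2-(triisopropylsilyloxy)phenyl]-2,2-dimethyl-8-{[(1S,2R)-2-phenylcyclohexyl]oxy}-9,10-dihydro-2H,8H-pyrano[2,3-f]chromene, via benzylic alkoxide 13 (not isolated), via migrated carbonate phenoxide 14 (not isolated), via ortho-quinone methide 15 (not isolated)
Conditions: 5 + 12 (1.5 equiv), LiBHEt3 (1.0 equiv), Et2O, −78 °C; then MgBr2·OEt2, −78 °C → rt
Reagents that add atoms: none
Why: Hydride adds to the aldehyde of 5 to give alkoxide 13, the Boc group moves from the phenol oxygen to that alkoxide (14), and with MgBr2 on warming tert-butyl carbonate leaves in a 1,4-elimination to give ortho-quinone methide 15, which 12 traps as it forms in an inverse-electron-demand hetero-Diels–Alder reaction. The closest known reaction type is the low-temperature release of ortho-quinone methides from O-Boc salicylaldehydes by a hydride or organometallic nucleophile and their diastereoselective [4+2] cycloaddition with enol ethers of trans-2-phenylcyclohexanol. A single hydride equivalent from LiBHEt3 is used, not a borohydride carrying four, because surplus hydride is known to reduce the quinone methide on to the methylphenol. Ring B closes by a concerted, asynchronous [4+2] cycloaddition in which the nucleophilic beta carbon of the enol ether (C6a) bonds to the methide carbon C11a and the carbonyl oxygen O5 bonds to the alkoxy-bearing carbon C6, ring A regaining aromaticity. C6a is controlled by the auxiliary: in the s-trans enol ether the phenyl group on the cyclohexane covers one face of the C=C and the quinone methide adds to the other, which for the (1S,2R) auxiliary and the E alkene should give (S)-C6a; the acetal carbon follows from suprafacial addition (aryl and alkoxy trans) and is removed in step 9. The step needs regioselectivity, secured by the matched polarisation of methide carbon and enol ether beta carbon; facial selectivity, secured by the auxiliary together with the geometric purity of 12; and preference for 12 over the chromene double bond, secured by the far higher nucleophilicity of the enol ether and its excess.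

Step 9
Reactants: 16 (8R,9S)-5-(benzyloxy)-9-[4-methoxy-2-(triisopropylsilyloxy)phenyl]-2,2-dimethyl-8-{[(1S,2R)-2-phenylcyclohexyl]oxy}-9,10-dihydro-2H,8H-pyrano[2,3-f]chromene
Product: 17 (9S)-5-(benzyloxy)-9-[4-methoxy-2-(triisopropylsilyloxy)phenyl]-2,2-dimethyl-9,10-dihydro-2H,8H-pyrano[2,3-f]chromene
Conditions: Et3SiH, BF3·OEt2, CH2Cl2, −78 °C
Reagents that add atoms: none
Why: Ionic hydrogenation of a mixed acetal; BF3 ionises the exocyclic C–O bond to the more basic auxiliary oxygen, the cyclic oxocarbenium ion is reduced by the silane to the C6 methylene and 11 is recovered, C6a is untouched, and the reduction is done now because the later C11a–O11 bond would not survive it.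

Step 10
Reactants: 17 (9S)-5-(benzyloxy)-9-[4-methoxy-2-(triisopropylsilyloxy)phenyl]-2,2-dimethyl-9,10-dihydro-2H,8H-pyrano[2,3-f]chromene
Product: 18 2-[(9S)-5-(benzyloxy)-2,2-dimethyl-9,10-dihydro-2H,8H-pyrano[2,3-f]chromen-9-yl]-5-methoxyphenol
Conditions: TBAF, THF, 0 °C
Reagents that add atoms: none
Why: Fluoride cleavage of the aryl silyl ether frees the 2'-hydroxyl needed for ring C; benzyl ether and chromene are inert to it.

Step 11
Reactants: 18 2-[(9S)-5-(benzyloxy)-2,2-dimethyl-9,10-dihydro-2H,8H-pyrano[2,3-f]chromen-9-yl]-5-methoxyphenol
Product: 20 (6aS,11aS)-3-(benzyloxy)-9-methoxypterocarpan with a 2,2-dimethyl-2H-pyran ring fused at C1 (oxygen) and C2, via C11a benzylic cation 19 (not isolated)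
Conditions: DDQ (1.1 equiv), NaHCO3, CH2Cl2, 0 °C → rt
Reagents that add atoms: none
Why: Known oxidative cyclisation of 2'-hydroxyisoflavans with DDQ; hydride abstraction from C11a gives cation 19, stabilised by the ortho oxygens O1 and O5 and the para benzyloxy group, and the phenol closes ring C in a 5-exo-trig mode, which can only give the cis fusion, so (S)-C6a fixes (S)-C11a; ring E as a chromene offers no competing benzylic hydrogen.

Step 12
Reactants: 20 (6aS,11aS)-3-(benzyloxy)-9-methoxypterocarpan with a 2,2-dimethyl-2H-pyran ring fused at C1 (oxygen) and C2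
Product: 21 (6aS,11aS)-3-hydroxy-9-methoxypterocarpan with a 2,2-dimethyl-3,4-dihydro-2H-pyran ring fused at C1 (oxygen) and C2 (CNP0207547.1)
Conditions: H2 (1 atm), Pd/C, EtOAc, rt
Reagents that add atoms: none
Why: Heterogeneous catalytic hydrogenation saturates the cis-disubstituted chromene double bond and hydrogenolyses the O-benzyl ether in one operation; neutral solvent, one atmosphere and stopping at the calculated uptake are chosen because the C11a–O11 bond of pterocarpans is cleaved only under acidic or forcing conditions, and no stereocentre is touched.

## Compound list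

1 | 2,4,6-trihydroxybenzaldehyde | O=Cc1c(O)cc(O)cc1O | starting material
2 | 4-(benzyloxy)-2,6-dihydroxybenzaldehyde | O=Cc1c(O)cc(OCc2ccccc2)cc1O | intermediate
3 | 3-methylbut-2-enal | CC(C)=CC=O | starting material
4 | 5-(benzyloxy)-7-hydroxy-2,2-dimethyl-2H-chromene-8-carbaldehyde | O=Cc1c(O)cc(OCc2ccccc2)c2C=CC(C)(C)Oc12 | intermediate
5 | tert-butyl [5-(benzyloxy)-8-formyl-2,2-dimethyl-2H-chromen-7-yl] carbonate | O=Cc1c(OC(=O)OC(C)(C)C)cc(OCc2ccccc2)c2C=CC(C)(C)Oc12 | intermediate
6 | 2-hydroxy-4-methoxybenzaldehyde | COc1ccc(C=O)c(O)c1 | starting material
7 | 4-methoxy-2-(triisopropylsilyloxy)benzaldehyde | COc1ccc(C=O)c(O[Si](C(C)C)(C(C)C)C(C)C)c1 | intermediate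
8 | 1-ethynyl-4-methoxy-2-(triisopropylsilyloxy)benzene | COc1ccc(C#C)c(O[Si](C(C)C)(C(C)C)C(C)C)c1 | intermediate
9 | Cp2Zr(Cl)-alkenyl intermediate, chlorobis(cyclopentadienyl){(E)-2-[4-methoxy-2-(triisopropylsilyloxy)phenyl]ethenyl}zirconium (cyclopentadienyl rings drawn sigma-bonded) | COc1ccc(/C=C/[Zr](Cl)(C2C=CC=C2)C2C=CC=C2)c(O[Si](C(C)C)(C(C)C)C(C)C)c1 | intermediate
10 | (E)-1-(2-iodoethenyl)-4-methoxy-2-(triisopropylsilyloxy)benzene | COc1ccc(/C=C/I)c(O[Si](C(C)C)(C(C)C)C(C)C)c1 | intermediate
11 | (1S,2R)-trans-2-phenylcyclohexanol | O[C@H]1CCCC[C@@H]1c1ccccc1 | starting material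
12 | (E)-2-[4-methoxy-2-(triisopropylsilyloxy)phenyl]ethenyl (1S,2R)-2-phenylcyclohexyl ether | COc1ccc(/C=C/O[C@H]2CCCC[C@@H]2c2ccccc2)c(O[Si](C(C)C)(C(C)C)C(C)C)c1 | intermediate
13 | tert-butyl [5-(benzyloxy)-8-(hydroxymethyl)-2,2-dimethyl-2H-chromen-7-yl] carbonate (formed in step 8 as its alkoxide) | OCc1c(OC(=O)OC(C)(C)C)cc(OCc2ccccc2)c2C=CC(C)(C)Oc12 | intermediate
14 | [5-(benzyloxy)-7-hydroxy-2,2-dimethyl-2H-chromen-8-yl]methyl tert-butyl carbonate (formed as its phenoxide) | CC(C)(C)OC(=O)OCc1c(O)cc(OCc2ccccc2)c2C=CC(C)(C)Oc12 | intermediate
15 | 5-(benzyloxy)-2,2-dimethyl-8-methylidene-2H-chromen-7(8H)-one (ortho-quinone methide of ring A) | C=C1C(=O)C=C(OCc2ccccc2)C2=C1OC(C)(C)C=C2 | intermediate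
16 | (8R,9S)-5-(benzyloxy)-9-[4-methoxy-2-(triisopropylsilyloxy)phenyl]-2,2-dimethyl-8-{[(1S,2R)-2-phenylcyclohexyl]oxy}-9,10-dihydro-2H,8H-pyrano[2,3-f]chromene (C9 is C6a, C8 is the acetal carbon C6) | COc1ccc(c(O[Si](C(C)C)(C(C)C)C(C)C)c1)[C@@H]1Cc2c(cc(OCc3ccccc3)c3C=CC(C)(C)Oc23)O[C@H]1O[C@H]1CCCC[C@@H]1c1ccccc1 | intermediate
17 | (9S)-5-(benzyloxy)-9-[4-methoxy-2-(triisopropylsilyloxy)phenyl]-2,2-dimethyl-9,10-dihydro-2H,8H-pyrano[2,3-f]chromene | COc1ccc(c(O[Si](C(C)C)(C(C)C)C(C)C)c1)[C@@H]1Cc2c(cc(OCc3ccccc3)c3C=CC(C)(C)Oc23)OC1 | intermediate
18 | 2-[(9S)-5-(benzyloxy)-2,2-dimethyl-9,10-dihydro-2H,8H-pyrano[2,3-f]chromen-9-yl]-5-methoxyphenol | COc1ccc(c(O)c1)[C@@H]1Cc2c(cc(OCc3ccccc3)c3C=CC(C)(C)Oc23)OC1 | intermediate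
19 | C11a benzylic cation of 18 (para-quinone methide oxocarbenium form) | COc1ccc(c(O)c1)[C@@H]1[CH+]c2c(cc(OCc3ccccc3)c3C=CC(C)(C)Oc23)OC1 | intermediate
20 | (6aS,11aS)-3-(benzyloxy)-9-methoxypterocarpan with a 2,2-dimethyl-2H-pyran ring fused at C1 (oxygen) and C2 (CH=CH) | COc1ccc2c(c1)O[C@@H]1c3c(cc(OCc5ccccc5)c4c3OC(C)(C)C=C4)OC[C@H]21 | intermediate
21 | (6aS,11aS)-3-hydroxy-9-methoxypterocarpan with a 2,2-dimethyl-3,4-dihydro-2H-pyran ring fused at C1 (oxygen) and C2 (CH2), CNP0207547.1 | COc1ccc2c(c1)O[C@@H]1c3c(cc(O)c4c3OC(C)(C)CC4)OC[C@H]21 | target

## Step count and risks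

Total: 12 steps. Longest linear sequence: 9 steps (6 to 21, steps 4–12); the ring A/E branch (1 to 5) is 3 steps.

**Step 8 (key step).** The quinone methide may be lost to self-condensation, or to reduction by any hydride left over, faster than the hindered beta-aryl enol ether captures it. Facial selectivity may also be lower than with unsubstituted vinyl ethers, because the aryl group sits on the reacting carbon.
Fallback: the hydride step and the release of the quinone methide are separated. From 5, the aldehyde is reduced under non-basic conditions (i-Bu2AlH, CH2Cl2, −78 °C, cold acidic quench), so the carbonate does not migrate and the neutral alcohol 13 is isolated. It is then deprotonated with t-BuMgCl in the presence of 12 (Et2O/toluene, −78 °C → rt), which starts the same carbonate transfer and elimination with a magnesium counter-ion and no hydride in the flask; the route is rejoined at 16. If selectivity is the shortfall, the C6a epimers of 16 are diastereomers and would be separated at that stage. This fallback makes no compound outside the list.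

**Step 11.** Over-oxidation is the main danger: a second hydride loss from C11a of the product would aromatise ring C to a benzofuran, and proton loss from C6a of cation 19 would give an isoflavene whose reprotonation erases the stereocentre. Slow capture of the cation by the hindered phenol would favour both.
Fallback: oxidation and ring closure are uncoupled. From 17, with the phenol still silylated, DDQ in CH2Cl2/MeOH should trap the cation as the C11a methyl ether F1. TBAF then gives the phenol F2, and a trace of mild acid (PPTS, CH2Cl2) ionises the C11a–OMe bond so that the phenol closes ring C, rejoining the route at 20.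

**Step 7.** The copper-catalysed coupling may be slow with a hindered secondary alcohol, and at 80 °C the alkoxide may take the silyl group from the aryl silyl ether.
Fallback: the enol ether is made by forming the C=C bond instead. From 11, paraformaldehyde and HCl give the chloromethyl ether F3, and PPh3 gives the phosphonium chloride F4. KOt-Bu converts F4 into the ylide F5, which reacts with aldehyde 7 in a Wittig reaction to give 12 together with its Z isomer F6. The isomers are separated by chromatography and only the E isomer 12 is carried on, since the Z isomer would lead to the opposite configuration at C6a.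

**Step 9.** The acid may attack the chromene double bond (protonation followed by hydride capture or dimerisation), or cleave the endocyclic C–O bond of the acetal.
Fallback: the acetal oxygen is removed without a strong Lewis acid. From 16, mild aqueous acid (PPTS, acetone/H2O) should give the lactol F7 and free 11. NaBH4 (MeOH, 0 °C, short reaction time, because C6a is alpha to the aldehyde in the open form) gives the diol F8, and a Mitsunobu closure (PPh3, DIAD) of the phenol on the primary alcohol rejoins the route at 17.

**Step 12.** Hydrogenolysis of the C11a–O11 bond may accompany debenzylation, because ring A is very electron-rich.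
Fallback: the two reductions are done separately. From 20, diimide (2-nitrobenzenesulfonylhydrazide, Et3N, CH2Cl2, rt) saturates the chromene without any metal and gives the benzyl ether F9. The benzyl group is then removed by transfer hydrogenolysis (Pd(OH)2/C, 1,4-cyclohexadiene, EtOH, rt), rejoining the route at 21.

## Further compounds

F0 | step 8 | none | none
F1 | step 11 | (9S)-5-(benzyloxy)-10-methoxy-9-[4-methoxy-2-(triisopropylsilyloxy)phenyl]-2,2-dimethyl-9,10-dihydro-2H,8H-pyrano[2,3-f]chromene (C10 epimers) | COc1ccc(c(O[Si](C(C)C)(C(C)C)C(C)C)c1)[C@@H]1C(OC)c2c(cc(OCc3ccccc3)c3C=CC(C)(C)Oc23)OC1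
F2 | step 11 | 2-[(9S)-5-(benzyloxy)-10-methoxy-2,2-dimethyl-9,10-dihydro-2H,8H-pyrano[2,3-f]chromen-9-yl]-5-methoxyphenol (C10 epimers) | COc1ccc(c(O)c1)[C@@H]1C(OC)c2c(cc(OCc3ccccc3)c3C=CC(C)(C)Oc23)OC1
F3 | step 7 | (1S,2R)-1-(chloromethoxy)-2-phenylcyclohexane | ClCO[C@H]1CCCC[C@@H]1c1ccccc1
F4 | step 7 | triphenyl({[(1S,2R)-2-phenylcyclohexyl]oxy}methyl)phosphonium chloride | [Cl-].c1ccc(cc1)[P+](CO[C@H]1CCCC[C@@H]1c1ccccc1)(c1ccccc1)c1ccccc1
F5 | step 7 | triphenyl({[(1S,2R)-2-phenylcyclohexyl]oxy}methylidene)phosphorane | c1ccc(cc1)P(=CO[C@H]1CCCC[C@@H]1c1ccccc1)(c1ccccc1)c1ccccc1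
F6 | step 7 | (Z)-2-[4-methoxy-2-(triisopropylsilyloxy)phenyl]ethenyl (1S,2R)-2-phenylcyclohexyl ether | COc1ccc(/C=C\O[C@H]2CCCC[C@@H]2c2ccccc2)c(O[Si](C(C)C)(C(C)C)C(C)C)c1
F7 | step 9 | (9S)-5-(benzyloxy)-9-[4-methoxy-2-(triisopropylsilyloxy)phenyl]-2,2-dimethyl-9,10-dihydro-2H,8H-pyrano[2,3-f]chromen-8-ol (anomers) | COc1ccc(c(O[Si](C(C)C)(C(C)C)C(C)C)c1)[C@@H]1Cc2c(cc(OCc3ccccc3)c3C=CC(C)(C)Oc23)OC1O
F8 | step 9 | 5-(benzyloxy)-8-{(2S)-3-hydroxy-2-[4-methoxy-2-(triisopropylsilyloxy)phenyl]propyl}-2,2-dimethyl-2H-chromen-7-ol | COc1ccc(c(O[Si](C(C)C)(C(C)C)C(C)C)c1)[C@@H](CO)Cc1c(O)cc(OCc2ccccc2)c2C=CC(C)(C)Oc12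
F9 | step 12 | (6aS,11aS)-3-(benzyloxy)-9-methoxypterocarpan with a 2,2-dimethyl-3,4-dihydro-2H-pyran ring fused at C1 (oxygen) and C2 | COc1ccc2c(c1)O[C@@H]1c3c(cc(OCc5ccccc5)c4c3OC(C)(C)CC4)OC[C@H]21
A1 | alternative 1 | methyl 2-diazo-2-{2-[(5,7-bis(tert-butyldimethylsilyloxy)-2,2-dimethylchroman-8-yl)methoxy]-4-methoxyphenyl}acetate | COC(=O)C(=[N+]=[N-])c1ccc(OC)cc1OCc1c(O[Si](C)(C)C(C)(C)C)cc(O[Si](C)(C)C(C)(C)C)c2c1OC(C)(C)CC2
A2 | alternative 1 | methyl (2S,3R)-2-[5,7-bis(tert-butyldimethylsilyloxy)-2,2-dimethylchroman-8-yl]-6-methoxy-2,3-dihydrobenzofuran-3-carboxylate (cis) | COc1ccc2c(c1)O[C@H](c1c(O[Si](C)(C)C(C)(C)C)cc(O[Si](C)(C)C(C)(C)C)c3c1OC(C)(C)CC3)[C@@H]2C(=O)OC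
A3 | alternative 2 | 5-bromo-3-{[cis-3-ethynyl-2',2'-dimethyl-5'-(triisopropylsilyloxy)-pyrano-fused chroman-4-yl]oxy}-2H-pyran-2-one (ether oxygen on the future C11a, ethynyl on the future C6a) | O=c1occ(Br)cc1O[C@@H]1c2c(cc(O[Si](C(C)C)(C(C)C)C(C)C)c3c2OC(C)(C)CC3)OC[C@@H]1C#C
A4 | alternative 2 | (6aS,11aS)-9-bromopterocarpan with ring E, 3-O-triisopropylsilyl ether | Brc1ccc2c(c1)O[C@@H]1c3c(cc(O[Si](C(C)C)(C(C)C)C(C)C)c4c3OC(C)(C)CC4)OC[C@H]21
A5 | alternative 3 | 2,2-dimethyl-5-(triisopropylsilyloxy)chroman-7-ol | Oc1cc(O[Si](C(C)C)(C(C)C)C(C)C)c2CCC(C)(C)Oc2c1
A6 | alternative 3 | 6-methoxybenzofuran-3-carbaldehyde | COc1ccc2c(c1)occ2C=O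
A7 | alternative 3 | cis-pterocarpan C6 lactol with ring E, 3-O-triisopropylsilyl ether (anomers) | COc1ccc2c(c1)O[C@@H]1c3c(cc(O[Si](C(C)C)(C(C)C)C(C)C)c4c3OC(C)(C)CC4)OC(O)[C@H]21
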